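## Retrosynthetic overview

1. The C4 ester is installed last by Mitsunobu esterification (inversion) of a 4-epi macrocyclic alcohol with the side-chain acid; a silyl ether on the primary allylic alcohol is then removed.
2. The ten-membered ring is closed at C3a–C4: CrCl2 converts an α-(bromomethyl)butenolide into an allylchromium (a lactone β-anion equivalent) that adds to a tethered aldehyde. This creates C3a, C4 and the exo-methylene lactone.
3. The butenolide comes from an intramolecular Morita–Baylis–Hillman reaction of an acrylate ester with its neighbouring α-acyloxy aldehyde, followed by SN2′ bromination.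
4. The (E)-trisubstituted alkene comes from a Horner–Wadsworth–Emmons reaction of an α-phosphono-γ-lactone (phosphonoacetate plus a chiral glycidyl ether, which sets C11a) with an aldehyde cut from a chiral-pool monoterpene alcohol (which sets C6). The lactone is then reduced to the diol.
5. Ring order: five-membered lactone first (step 11), ten-membered carbocycle second (step 13).

Assumption: locants follow cyclodeca[b]furan numbering (O1, C2=O, C3, C3a, C4–C11, C11a); the target read from the SMILES is (3aR,4S,6R,9E,11aS) with a (2Z) side chain.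

## Route

Step 1
Reactants: 1 (R)-linalool
Product: 3 (3R)-3,7-dimethyloct-6-ene-1,3-diol, via alkylborane 2 (not isolated)
Conditions: 9-BBN, THF, 0 °C → rt; then aq. NaOH, H2O2, 0 °C
Reagents that add atoms: hydrogen peroxide (OO)
Why: Hydroboration–oxidation: 9-BBN adds anti-Markovnikov to the monosubstituted vinyl group only (the trisubstituted alkene is untouched) and oxidation gives the primary alcohol; the tertiary stereocentre (later C6) is not involved.

Step 2
Reactants: 3 (3R)-3,7-dimethyloct-6-ene-1,3-diol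
Product: 4 (4R)-2,2,4-trimethyl-4-(4-methylpent-3-en-1-yl)-1,3-dioxane
Conditions: Me2C(OMe)2, PPTS (cat.), CH2Cl2, rt
Reagents that add atoms: 2,2-dimethoxypropane (COC(C)(C)OC)
Why: Acid-catalysed transacetalisation ties the primary/tertiary 1,3-diol into a six-membered acetonide, masking both hydroxyls until step 9.

Step 3
Reactants: 4 (4R)-2,2,4-trimethyl-4-(4-methylpent-3-en-1-yl)-1,3-dioxane
Product: 6 3-[(4R)-2,2,4-trimethyl-1,3-dioxan-4-yl]propanal, via ozonide 5 (not isolated)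
Conditions: O3, CH2Cl2, −78 °C; then PPh3, −78 °C → rt
Reagents that add atoms: ozone ([O-][O+]=O)
Why: Ozonolysis with reductive work-up cleaves the electron-rich trisubstituted alkene to the aldehyde and acetone; the ketal has no acetal C–H and survives.

Step 4
Reactants: 7 triethyl phosphonoacetate; 8 (S)-glycidyl trityl ether
Product: 10 diethyl {(5S)-2-oxo-5-[(trityloxy)methyl]oxolan-3-yl}phosphonate, via sodium alkoxide 9 (not isolated)
Conditions: NaH, THF/DMF, 0 → 70 °C; then 1 M HCl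
Reagents that add atoms: none
Why: Epoxide alkylation–lactonisation: the phosphonoacetate anion opens the epoxide at its terminal carbon (SN2, the stereocentre is untouched and becomes C11a) and the resulting alkoxide closes onto the ester to give the α-phosphono-γ-lactone (C3 epimers, irrelevant).

Step 5
Reactants: 10 diethyl {(5S)-2-oxo-5-[(trityloxy)methyl]oxolan-3-yl}phosphonate; 6 3-[(4R)-2,2,4-trimethyl-1,3-dioxan-4-yl]propanal
Product: 11 (3E,5S)-3-{3-[(4R)-2,2,4-trimethyl-1,3-dioxan-4-yl]propylidene}-5-[(trityloxy)methyl]oxolan-2-one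
Conditions: t-BuOK, THF, −78 → 0 °C; the minor Z isomer is removed by chromatography
Reagents that add atoms: none
Why: Horner–Wadsworth–Emmons olefination of the lactone phosphonate gives mainly the (E)-alkylidene lactone (chain trans to C=O, cis to the ring CH2), which fixes the geometry of the future C9=C10 bond.

Step 6
Reactants: 11 (3E,5S)-3-{3-[(4R)-2,2,4-trimethyl-1,3-dioxan-4-yl]propylidene}-5-[(trityloxy)methyl]oxolan-2-one
Product: 12 (2S,4E)-4-(hydroxymethyl)-7-[(4R)-2,2,4-trimethyl-1,3-dioxan-4-yl]-1-(trityloxy)hept-4-en-2-ol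
Conditions: DIBAL-H (4 equiv), CH2Cl2, −78 → 0 °C; Rochelle salt work-up
Reagents that add atoms: none
Why: DIBAL-H reduces the conjugated lactone by 1,2-addition through the lactol to the allylic diol, leaving the alkene geometry, ketal and trityl ether intact.

Step 7
Reactants: 12 (2S,4E)-4-(hydroxymethyl)-7-[(4R)-2,2,4-trimethyl-1,3-dioxan-4-yl]-1-(trityloxy)hept-4-en-2-ol
Product: 13 (2S,4E)-4-{[tert-butyl(diphenyl)silyl]oxymethyl}-7-[(4R)-2,2,4-trimethyl-1,3-dioxan-4-yl]-1-(trityloxy)hept-4-en-2-ol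
Conditions: TBDPSCl (1.05 equiv), imidazole, CH2Cl2, 0 °C
Reagents that add atoms: tert-butyl(chloro)diphenylsilane (CC(C)(C)[Si](Cl)(c1ccccc1)c1ccccc1)
Why: Selective silylation: the bulky silyl chloride reacts with the primary allylic hydroxyl and leaves the secondary one free.

Step 8
Reactants: 13 (2S,4E)-4-{[tert-butyl(diphenyl)silyl]oxymethyl}-7-[(4R)-2,2,4-trimethyl-1,3-dioxan-4-yl]-1-(trityloxy)hept-4-en-2-ol
Product: 14 (2S,4E)-4-{[tert-butyl(diphenyl)silyl]oxymethyl}-7-[(4R)-2,2,4-trimethyl-1,3-dioxan-4-yl]-1-(trityloxy)hept-4-en-2-yl prop-2-enoate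
Conditions: CH2=CHCOCl, i-Pr2NEt, CH2Cl2, −40 → 0 °C
Reagents that add atoms: acryloyl chloride (C=CC(Cl)=O)
Why: O-acylation of the secondary alcohol with an acid chloride and a hindered base (no amine conjugate addition) installs the three carbons of the future lactone.

Step 9
Reactants: 14 (2S,4E)-4-{[tert-butyl(diphenyl)silyl]oxymethyl}-7-[(4R)-2,2,4-trimethyl-1,3-dioxan-4-yl]-1-(trityloxy)hept-4-en-2-yl prop-2-enoate
Product: 15 (2S,4E,8R)-4-{[tert-butyl(diphenyl)silyl]oxymethyl}-1,8,10-trihydroxy-8-methyldec-4-en-2-yl prop-2-enoate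
Conditions: AcOH/THF/H2O (4:1:1), 40 °C; crude product used at once
Reagents that add atoms: none
Why: Acid hydrolysis removes the trityl ether (SN1) and the acetonide while the TBDPS ether and acrylate survive; immediate use limits 1,2-acyl migration.

Step 10
Reactants: 15 (2S,4E,8R)-4-{[tert-butyl(diphenyl)silyl]oxymethyl}-1,8,10-trihydroxy-8-methyldec-4-en-2-yl prop-2-enoate
Product: 16 (2S,4E,8R)-4-{[tert-butyl(diphenyl)silyl]oxymethyl}-8-hydroxy-8-methyl-1,10-dioxodec-4-en-2-yl prop-2-enoate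
Conditions: Dess–Martin periodinane (2.5 equiv), CH2Cl2, 0 °C → rt
Reagents that add atoms: none
Why: Dess–Martin oxidation converts both primary alcohols into aldehydes under non-basic conditions (the tertiary alcohol is inert and the α-acyloxy stereocentre is not enolised).

Step 11
Reactants: 16 (2S,4E,8R)-4-{[tert-butyl(diphenyl)silyl]oxymethyl}-8-hydroxy-8-methyl-1,10-dioxodec-4-en-2-yl prop-2-enoate
Product: 17 (3R,6E)-7-{[tert-butyl(diphenyl)silyl]oxymethyl}-3-hydroxy-8-[(2S)-3-hydroxy-4-methylidene-5-oxooxolan-2-yl]-3-methyloct-6-enal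
Conditions: DABCO (1 equiv), CH2Cl2, rt
Reagents that add atoms: none
Why: Intramolecular Morita–Baylis–Hillman reaction: the DABCO–acrylate enolate adds to the adjacent activated α-acyloxy aldehyde (five-membered ring, strongly favoured over the remote aldehyde); the new carbinol centre is a mixture and is erased in step 12.

Step 12
Reactants: 17 (3R,6E)-7-{[tert-butyl(diphenyl)silyl]oxymethyl}-3-hydroxy-8-[(2S)-3-hydroxy-4-methylidene-5-oxooxolan-2-yl]-3-methyloct-6-enal
Product: 18 (3R,6E)-8-[(2S)-4-(bromomethyl)-5-oxo-2,5-dihydrofuran-2-yl]-7-{[tert-butyl(diphenyl)silyl]oxymethyl}-3-hydroxy-3-methyloct-6-enal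
Conditions: NBS, Me2S, CH2Cl2, −20 → 0 °C
Reagents that add atoms: N-bromosuccinimide (O=C1CCC(=O)N1Br)
Why: Corey–Kim-type activation of the allylic alcohol and SN2′ attack of bromide on the exo-methylene gives the conjugated 3-(bromomethyl)butenolide (the usual allylic transposition of Baylis–Hillman alcohols); the tertiary alcohol and the aldehyde do not react.

Step 13
Reactants: 18 (3R,6E)-8-[(2S)-4-(bromomethyl)-5-oxo-2,5-dihydrofuran-2-yl]-7-{[tert-butyl(diphenyl)silyl]oxymethyl}-3-hydroxy-3-methyloct-6-enal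
Product: 20 (3aS,4R,6R,9E,11aS)-10-{[tert-butyl(diphenyl)silyl]oxymethyl}-4,6-dihydroxy-6-methyl-3-methylidene-3a,4,5,6,7,8,11,11a-octahydrocyclodeca[b]furan-2(3H)-one, via allylchromium 19 (not isolated)
Conditions: CrCl2 (8 equiv), THF, rt, slow addition of 18 (final 2 mM)
Reagents that add atoms: none
Why: Intramolecular Nozaki–Hiyama allylation: CrCl2 turns the electrophilic bromomethyl butenolide into an allylchromium whose nucleophilic γ-carbon (the former Michael-acceptor β-carbon, C3a) attacks the aldehyde carbon, closing the ten-membered ring and regenerating the exo-methylene lactone. The C3a–C4 bond is expected to form on the butenolide face anti to the C11a substituent (trans lactone), and the E-locked allyl unit is expected to react through a Zimmerman–Traxler chair with the aldehyde chain equatorial, giving the 3a,4-anti (4R) carbinol that step 17 inverts.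

Step 14
Reactants: 21 ethyl but-2-ynoate
Product: 23 ethyl (2Z)-2-(hydroxymethyl)but-2-enoate, via vinylalane 22 (not isolated)
Conditions: DIBAL-H, NMO, THF, 0 °C; then CH2O (gas, from paraformaldehyde), 0 °C → rt; aq. work-up
Reagents that add atoms: formaldehyde (C=O)
Why: Vinylalumination: syn-hydroalumination of the ynoate gives the α-alumino enoate (allenolate), which is hydroxymethylated on the side of the β-hydrogen, leaving the methyl cis to the ester (Z, angelate-type geometry).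

Step 15
Reactants: 23 ethyl (2Z)-2-(hydroxymethyl)but-2-enoate
Product: 24 (2Z)-2-(hydroxymethyl)but-2-enoic acid
Conditions: LiOH, THF/H2O, 0 °C → rt; then HCl to pH 2
Reagents that add atoms: lithium hydroxide ([Li+].[OH-])
Why: Saponification at low temperature hydrolyses the ethyl ester without Z→E isomerisation.

Step 16
Reactants: 24 (2Z)-2-(hydroxymethyl)but-2-enoic acid
Product: 25 (2Z)-2-(acetoxymethyl)but-2-enoic acid
Conditions: Ac2O, pyridine, 0 °C → rt; aq. work-up
Reagents that add atoms: acetic anhydride (CC(=O)OC(C)=O)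
Why: Acetylation of the primary alcohol; any mixed anhydride at the acid is hydrolysed on aqueous work-up.

Step 17
Reactants: 20 (3aS,4R,6R,9E,11aS)-10-{[tert-butyl(diphenyl)silyl]oxymethyl}-4,6-dihydroxy-6-methyl-3-methylidene-3a,4,5,6,7,8,11,11a-octahydrocyclodeca[b]furan-2(3H)-one; 25 (2Z)-2-(acetoxymethyl)but-2-enoic acid
Product: 27 (3aR,4S,6R,9E,11aS)-10-{[tert-butyl(diphenyl)silyl]oxymethyl}-6-hydroxy-6-methyl-3-methylidene-2-oxo-2,3,3a,4,5,6,7,8,11,11a-decahydrocyclodeca[b]furan-4-yl (2Z)-2-(acetoxymethyl)but-2-enoate, via oxyphosphonium salt 26 (not isolated)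
Conditions: PPh3, DIAD, toluene, 0 °C → rt
Reagents that add atoms: none
Why: Mitsunobu esterification: the secondary C4 alcohol is activated as its oxyphosphonium ion and displaced by the carboxylate with SN2 inversion (4R → 4S), installing the side chain with the target configuration; the tertiary C6 alcohol is not activated.

Step 18
Reactants: 27 (3aR,4S,6R,9E,11aS)-10-{[tert-butyl(diphenyl)silyl]oxymethyl}-6-hydroxy-6-methyl-3-methylidene-2-oxo-2,3,3a,4,5,6,7,8,11,11a-decahydrocyclodeca[b]furan-4-yl (2Z)-2-(acetoxymethyl)but-2-enoate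
Product: 28 (3aR,4S,6R,9E,11aS)-6-hydroxy-10-(hydroxymethyl)-6-methyl-3-methylidene-2-oxo-2,3,3a,4,5,6,7,8,11,11a-decahydrocyclodeca[b]furan-4-yl (2Z)-2-(acetoxymethyl)but-2-enoate
Conditions: HF·pyridine, pyridine/THF, 0 °C → rt
Reagents that add atoms: none
Why: Buffered fluoride desilylation frees the primary allylic alcohol without touching the allylic acetate, the α-methylene lactone or the tertiary alcohol.

## Compound list

1 | (R)-linalool, (3R)-3,7-dimethylocta-1,6-dien-3-ol | CC(C)=CCC[C@@](C)(O)C=C | starting material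
2 | 9-[(3S)-3-hydroxy-3,7-dimethyloct-6-en-1-yl]-9-borabicyclo[3.3.1]nonane | CC(C)=CCC[C@@](C)(O)CCB1C2CCCC1CCC2 | intermediate
3 | (3R)-3,7-dimethyloct-6-ene-1,3-diol | CC(C)=CCC[C@@](C)(O)CCO | intermediate
4 | (4R)-2,2,4-trimethyl-4-(4-methylpent-3-en-1-yl)-1,3-dioxane | CC(C)=CCC[C@@]1(C)OC(C)(C)OCC1 | intermediate
5 | 3,3-dimethyl-5-{2-[(4R)-2,2,4-trimethyl-1,3-dioxan-4-yl]ethyl}-1,2,4-trioxolane (ozonide) | CC1(C)OOC(CC[C@@]2(C)OC(C)(C)OCC2)O1 | intermediate
6 | 3-[(4R)-2,2,4-trimethyl-1,3-dioxan-4-yl]propanal | O=CCC[C@@]1(C)OC(C)(C)OCC1 | intermediate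
7 | triethyl phosphonoacetate | CCOC(=O)CP(=O)(OCC)OCC | starting material
8 | (S)-glycidyl trityl ether, (2S)-2-[(trityloxy)methyl]oxirane | C1O[C@@H]1COC(c1ccccc1)(c1ccccc1)c1ccccc1 | starting material
9 | sodium alkoxide of ethyl (4S)-2-(diethoxyphosphoryl)-4-hydroxy-5-(trityloxy)pentanoate | CCOC(=O)C(C[C@H]([O-])COC(c1ccccc1)(c1ccccc1)c1ccccc1)P(=O)(OCC)OCC.[Na+] | intermediate
10 | diethyl {(5S)-2-oxo-5-[(trityloxy)methyl]oxolan-3-yl}phosphonate (C3 epimers) | CCOP(=O)(OCC)C1C[C@@H](COC(c2ccccc2)(c2ccccc2)c2ccccc2)OC1=O | intermediate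
11 | (3E,5S)-3-{3-[(4R)-2,2,4-trimethyl-1,3-dioxan-4-yl]propylidene}-5-[(trityloxy)methyl]oxolan-2-one | O=C1O[C@H](COC(c2ccccc2)(c2ccccc2)c2ccccc2)C/C1=C\CC[C@@]1(C)OC(C)(C)OCC1 | intermediate
12 | (2S,4E)-4-(hydroxymethyl)-7-[(4R)-2,2,4-trimethyl-1,3-dioxan-4-yl]-1-(trityloxy)hept-4-en-2-ol | OC/C(=C/CC[C@@]1(C)OC(C)(C)OCC1)C[C@H](O)COC(c1ccccc1)(c1ccccc1)c1ccccc1 | intermediate
13 | (2S,4E)-4-{[tert-butyl(diphenyl)silyl]oxymethyl}-7-[(4R)-2,2,4-trimethyl-1,3-dioxan-4-yl]-1-(trityloxy)hept-4-en-2-ol | CC(C)(C)[Si](c1ccccc1)(c1ccccc1)OC/C(=C/CC[C@@]1(C)OC(C)(C)OCC1)C[C@H](O)COC(c1ccccc1)(c1ccccc1)c1ccccc1 | intermediate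
14 | (2S,4E)-4-{[tert-butyl(diphenyl)silyl]oxymethyl}-7-[(4R)-2,2,4-trimethyl-1,3-dioxan-4-yl]-1-(trityloxy)hept-4-en-2-yl prop-2-enoate | CC(C)(C)[Si](c1ccccc1)(c1ccccc1)OC/C(=C/CC[C@@]1(C)OC(C)(C)OCC1)C[C@H](OC(=O)C=C)COC(c1ccccc1)(c1ccccc1)c1ccccc1 | intermediate
15 | (2S,4E,8R)-4-{[tert-butyl(diphenyl)silyl]oxymethyl}-1,8,10-trihydroxy-8-methyldec-4-en-2-yl prop-2-enoate | CC(C)(C)[Si](c1ccccc1)(c1ccccc1)OC/C(=C/CC[C@@](C)(O)CCO)C[C@H](OC(=O)C=C)CO | intermediate
16 | (2S,4E,8R)-4-{[tert-butyl(diphenyl)silyl]oxymethyl}-8-hydroxy-8-methyl-1,10-dioxodec-4-en-2-yl prop-2-enoate | CC(C)(C)[Si](c1ccccc1)(c1ccccc1)OC/C(=C/CC[C@@](C)(O)CC=O)C[C@H](OC(=O)C=C)C=O | intermediate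
17 | (3R,6E)-7-{[tert-butyl(diphenyl)silyl]oxymethyl}-3-hydroxy-8-[(2S)-3-hydroxy-4-methylidene-5-oxooxolan-2-yl]-3-methyloct-6-enal (both carbinol epimers) | C=C1C(=O)O[C@@H](C/C(CO[Si](c2ccccc2)(c2ccccc2)C(C)(C)C)=C\CC[C@@](C)(O)CC=O)C1O | intermediate
18 | (3R,6E)-8-[(2S)-4-(bromomethyl)-5-oxo-2,5-dihydrofuran-2-yl]-7-{[tert-butyl(diphenyl)silyl]oxymethyl}-3-hydroxy-3-methyloct-6-enal | BrCC1=C[C@H](C/C(CO[Si](c2ccccc2)(c2ccccc2)C(C)(C)C)=C\CC[C@@](C)(O)CC=O)OC1=O | intermediate
19 | allylchromium(III) dichloride derived from 18 ({(5S)-2-oxo-5-substituted-2,5-dihydrofuran-3-yl}methylchromium dichloride) | Cl[Cr](Cl)CC1=C[C@H](C/C(CO[Si](c2ccccc2)(c2ccccc2)C(C)(C)C)=C\CC[C@@](C)(O)CC=O)OC1=O | intermediate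
20 | (3aS,4R,6R,9E,11aS)-10-{[tert-butyl(diphenyl)silyl]oxymethyl}-4,6-dihydroxy-6-methyl-3-methylidene-3a,4,5,6,7,8,11,11a-octahydrocyclodeca[b]furan-2(3H)-one | C=C1C(=O)O[C@H]2C/C(CO[Si](c3ccccc3)(c3ccccc3)C(C)(C)C)=C\CC[C@@](C)(O)C[C@@H](O)[C@H]12 | intermediate
21 | ethyl but-2-ynoate | CCOC(=O)C#CC | starting material
22 | ethyl (2E)-2-(diisobutylalumanyl)but-2-enoate (α-alumino enoate / allenolate) | CCOC(=O)/C(=C\C)[Al](CC(C)C)CC(C)C | intermediate
23 | ethyl (2Z)-2-(hydroxymethyl)but-2-enoate | CCOC(=O)/C(=C\C)CO | intermediate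
24 | (2Z)-2-(hydroxymethyl)but-2-enoic acid | OC(=O)/C(=C\C)CO | intermediate
25 | (2Z)-2-(acetoxymethyl)but-2-enoic acid | OC(=O)/C(=C\C)COC(C)=O | intermediate
26 | C4-oxytriphenylphosphonium salt of 20 with the carboxylate of 25 | C=C1C(=O)O[C@H]2C/C(CO[Si](c3ccccc3)(c3ccccc3)C(C)(C)C)=C\CC[C@@](C)(O)C[C@@H](O[P+](c3ccccc3)(c3ccccc3)c3ccccc3)[C@H]12.[O-]C(=O)/C(=C\C)COC(C)=O | intermediate
27 | (3aR,4S,6R,9E,11aS)-10-{[tert-butyl(diphenyl)silyl]oxymethyl}-6-hydroxy-6-methyl-3-methylidene-2-oxo-2,3,3a,4,5,6,7,8,11,11a-decahydrocyclodeca[b]furan-4-yl (2Z)-2-(acetoxymethyl)but-2-enoate | C=C1C(=O)O[C@H]2C/C(CO[Si](c3ccccc3)(c3ccccc3)C(C)(C)C)=C\CC[C@@](C)(O)C[C@H](OC(=O)/C(=C\C)COC(C)=O)[C@H]12 | intermediate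
28 | (3aR,4S,6R,9E,11aS)-6-hydroxy-10-(hydroxymethyl)-6-methyl-3-methylidene-2-oxo-2,3,3a,4,5,6,7,8,11,11a-decahydrocyclodeca[b]furan-4-yl (2Z)-2-(acetoxymethyl)but-2-enoate (CNP0313132.1) | C=C1C(=O)O[C@H]2C/C(CO)=C\CC[C@@](C)(O)C[C@H](OC(=O)/C(=C\C)COC(C)=O)[C@H]12 | target

## Step count and risks

Total step count: 18. Longest linear sequence: 14 (steps 1–3, 5–13, 17, 18).

Step 13 is the most likely to fail. The ring closure may oligomerise, and both the trans ring fusion and the 4R outcome are predictions from general models (anti attack on the butenolide, chair transition state), not from precedent on this ring system. Fallback: setting out from 18, Pd-catalysed stannylation with hexabutylditin gives the allylstannane F1. BF3·OEt2 at −78 °C under high dilution then closes the ring by a Lewis-acid-promoted SE2′ addition through an open transition state, which is syn-selective and gives the (4S)-alcohol F2. Yamaguchi esterification of F2 with 25 (retention) comes back to the route at 27, bypassing 20 and the Mitsunobu step.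

Step 17 is the second risk. The Mitsunobu reaction at the hindered C4 alcohol may give elimination to the diene, and PPh3 can attack the allylic acetate of the acid. Fallback: setting out from 20, chloromethanesulfonyl chloride and pyridine give the C4 chloromethanesulfonate F3 (the tertiary alcohol is untouched). Displacement of this isolated sulfonate with the caesium salt of 25 (18-crown-6, toluene, 40 °C) inverts C4 and comes back to the route at 27.

Step 11 is the third risk. DABCO may epimerise the α-acyloxy aldehyde centre (future C11a) or the cyclisation may stall. Fallback: setting out from 13, acylation with 2-bromoacryloyl chloride gives the 2-bromoacrylate F4. Aqueous acetic acid gives the triol F5 and Dess–Martin oxidation gives the dialdehyde F6. CrCl2 with catalytic NiCl2 (Nozaki–Hiyama–Kishi) then generates the α-acrylate vinylchromium under neutral conditions; it adds to the neighbouring aldehyde and comes back to the route at 17.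

## Further compounds

F1 | step 13 | (3R,6E)-7-{[tert-butyl(diphenyl)silyl]oxymethyl}-3-hydroxy-3-methyl-8-{(2S)-5-oxo-4-[(tributylstannyl)methyl]-2,5-dihydrofuran-2-yl}oct-6-enal | CCCC[Sn](CCCC)(CCCC)CC1=C[C@H](C/C(CO[Si](c2ccccc2)(c2ccccc2)C(C)(C)C)=C\CC[C@@](C)(O)CC=O)OC1=O
F2 | step 13 | (3aS,4S,6R,9E,11aS)-10-{[tert-butyl(diphenyl)silyl]oxymethyl}-4,6-dihydroxy-6-methyl-3-methylidene-3a,4,5,6,7,8,11,11a-octahydrocyclodeca[b]furan-2(3H)-one | C=C1C(=O)O[C@H]2C/C(CO[Si](c3ccccc3)(c3ccccc3)C(C)(C)C)=C\CC[C@@](C)(O)C[C@H](O)[C@H]12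
F3 | step 17 | (3aR,4R,6R,9E,11aS)-10-{[tert-butyl(diphenyl)silyl]oxymethyl}-6-hydroxy-6-methyl-3-methylidene-2-oxo-2,3,3a,4,5,6,7,8,11,11a-decahydrocyclodeca[b]furan-4-yl chloromethanesulfonate | C=C1C(=O)O[C@H]2C/C(CO[Si](c3ccccc3)(c3ccccc3)C(C)(C)C)=C\CC[C@@](C)(O)C[C@@H](OS(=O)(=O)CCl)[C@H]12
F4 | step 11 | (2S,4E)-4-{[tert-butyl(diphenyl)silyl]oxymethyl}-7-[(4R)-2,2,4-trimethyl-1,3-dioxan-4-yl]-1-(trityloxy)hept-4-en-2-yl 2-bromoprop-2-enoate | CC(C)(C)[Si](c1ccccc1)(c1ccccc1)OC/C(=C/CC[C@@]1(C)OC(C)(C)OCC1)C[C@H](OC(=O)C(Br)=C)COC(c1ccccc1)(c1ccccc1)c1ccccc1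
F5 | step 11 | (2S,4E,8R)-4-{[tert-butyl(diphenyl)silyl]oxymethyl}-1,8,10-trihydroxy-8-methyldec-4-en-2-yl 2-bromoprop-2-enoate | CC(C)(C)[Si](c1ccccc1)(c1ccccc1)OC/C(=C/CC[C@@](C)(O)CCO)C[C@H](OC(=O)C(Br)=C)CO
F6 | step 11 | (2S,4E,8R)-4-{[tert-butyl(diphenyl)silyl]oxymethyl}-8-hydroxy-8-methyl-1,10-dioxodec-4-en-2-yl 2-bromoprop-2-enoate | CC(C)(C)[Si](c1ccccc1)(c1ccccc1)OC/C(=C/CC[C@@](C)(O)CC=O)C[C@H](OC(=O)C(Br)=C)C=O
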